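**Retrosynthetic overview**

1. The target is released in one final hydrogenation (one C=C and four O-benzyl groups) from a tetra-O-benzyl stilbene. That C=C is the future CH2–CH2 bridge between the 3-methoxyphenyl ring and catechol ring A (the ring with the biaryl bond ortho to an OH). It is made by joining two aldehyde carbons of like (electrophilic) polarity: a Ru(II)-catalysed reductive cross-coupling of a biaryl aldehyde with the N–H hydrazone of 3-methoxybenzaldehyde (carbonyl umpolung; N2 and water are the by-products).
2. Enabling feature: both bridge carbons are benzylic CH2 groups bonded directly to arene carbons (C1 of the 3-methoxyphenyl ring and the ring-A carbon meta to the biaryl bond). Each is therefore the formyl carbon of a non-enolisable aryl aldehyde, and the bridge has no stereocentre, so alkene geometry is irrelevant.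
3. The biaryl aldehyde comes from a Suzuki–Miyaura coupling (ring A–ring B bond) of a ring-A formyl boronate (from 3-bromo-4,5-dihydroxybenzaldehyde) with a ring-B bromide that already holds its saturated 3-methoxyphenethyl arm (Wittig, then diimide, from 2-bromo-4,5-bis(benzyloxy)benzaldehyde).
4. No ring is built; all four benzene rings are bought. Order of assembly: ring B with the first anisole ring, then ring A, then the second anisole ring.

Key step: step 7

Assumption: the target has no stereocentre, and its biaryl axis (only two ortho substituents, one OH and one CH2CH2Ar) should rotate freely at room temperature. It is therefore a single achiral compound and no stereocontrol is needed.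

**Route**

Step 1
Reactants: 1 3,4-bis(benzyloxy)benzaldehyde
Product: 2 2-bromo-4,5-bis(benzyloxy)benzaldehyde
Conditions: Br2, NaOAc, AcOH, rt
Reagents that add atoms: bromine, BrBr
Why: Electrophilic aromatic bromination should go to C6, para to the 3-benzyloxy group (the 4-benzyloxy group is engaged in conjugation with the formyl group), as is general for 3,4-dialkoxybenzaldehydes.

Step 2
Reactants: 2 2-bromo-4,5-bis(benzyloxy)benzaldehyde; 3 (3-methoxybenzyl)triphenylphosphonium chloride
Product: 5 1,2-bis(benzyloxy)-4-bromo-5-[2-(3-methoxyphenyl)ethenyl]benzene (E/Z mixture), via phosphorus ylide 4 (not isolated)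
Conditions: KOtBu, THF, 0 °C to rt
Reagents that add atoms: none
Why: Wittig olefination of an aryl aldehyde with a semi-stabilised benzylic ylide should give the stilbene as an E/Z mixture, which is acceptable because the alkene is saturated in the next step.

Step 3
Reactants: 5 1,2-bis(benzyloxy)-4-bromo-5-[2-(3-methoxyphenyl)ethenyl]benzene
Product: 6 1,2-bis(benzyloxy)-4-bromo-5-[2-(3-methoxyphenyl)ethyl]benzene
Conditions: TsNHNH2, NaOAc, DME/H2O, reflux
Reagents that add atoms: none
Why: Diimide reduction (concerted transfer of two hydrogens from HN=NH made in the flask) should saturate the stilbene C=C and leave the aryl bromide and the benzyl ethers untouched, which catalytic hydrogenation would put at risk.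

Step 4
Reactants: 7 3-bromo-4,5-dihydroxybenzaldehyde
Product: 8 3,4-bis(benzyloxy)-5-bromobenzaldehyde
Conditions: BnBr, K2CO3, DMF, 60 °C
Reagents that add atoms: benzyl bromide, BrCc1ccccc1
Why: Williamson ether synthesis on both phenoxides; benzyl is chosen so that all four catechol oxygens can be freed in the last step without touching the aryl methyl ethers.

Step 5
Reactants: 8 3,4-bis(benzyloxy)-5-bromobenzaldehyde
Product: 9 3,4-bis(benzyloxy)-5-(4,4,5,5-tetramethyl-1,3,2-dioxaborolan-2-yl)benzaldehyde
Conditions: B2pin2, Pd(dppf)Cl2 (cat.), KOAc, 1,4-dioxane, 90 °C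
Reagents that add atoms: bis(pinacolato)diboron, CC1(C)OB(OC1(C)C)B1OC(C)(C)C(C)(C)O1
Why: Miyaura borylation tolerates the free aldehyde, and the weak base KOAc should prevent the new boronate from coupling with unreacted bromide.

Step 6
Reactants: 9 3,4-bis(benzyloxy)-5-(4,4,5,5-tetramethyl-1,3,2-dioxaborolan-2-yl)benzaldehyde; 6 1,2-bis(benzyloxy)-4-bromo-5-[2-(3-methoxyphenyl)ethyl]benzene
Product: 10 4',5,5',6-tetrakis(benzyloxy)-2'-[2-(3-methoxyphenyl)ethyl]-[1,1'-biphenyl]-3-carbaldehyde
Conditions: Pd(OAc)2 (cat.), SPhos (cat.), K3PO4, toluene/H2O, 90 °C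
Reagents that add atoms: none
Why: Suzuki–Miyaura coupling forms the ring A–ring B bond; SPhos is chosen for the electron-rich ortho-alkyl bromide and the ortho-alkoxy boronate, and the new axis, with only two ortho substituents, needs no stereocontrol.

Step 7
Reactants: 10 4',5,5',6-tetrakis(benzyloxy)-2'-[2-(3-methoxyphenyl)ethyl]-[1,1'-biphenyl]-3-carbaldehyde; 11 3-methoxybenzaldehyde
Product: 13 2,3,4',5'-tetrakis(benzyloxy)-5-[2-(3-methoxyphenyl)ethenyl]-2'-[2-(3-methoxyphenyl)ethyl]-1,1'-biphenyl (E/Z mixture), via 3-methoxybenzaldehyde hydrazone 12 (not isolated)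
Conditions: 11 (1.5 equiv), N2H4·H2O (1 equiv per 11), THF, rt; then 10, [Ru(p-cymene)Cl2]2 (cat.), dmpe (cat.), KOtBu (substoichiometric), THF, 45 °C
Reagents that add atoms: none
Why: This is a Ru(II)-catalysed, hydrazone-mediated reductive cross-coupling of two carbonyl groups (carbonyl umpolung, a catalytic and cross-selective relative of the McMurry coupling): the Ru–dmpe complex binds the deprotonated N–H hydrazone 12 and aldehyde 10, and the hydrazone carbon, now a carbanion equivalent, attacks the formyl carbon of 10 through a six-membered chair-like transition state to form the new C–C bond. The Ru-bound adduct then loses N2 under base and expels hydroxide in an E1cB-type step, which gives the C=C bond with N2 and water as the only by-products. The closest known reaction type is the Ru(II)/bisphosphine-catalysed olefination of aryl aldehydes and ketones with N–H hydrazones of aryl aldehydes, mechanistically a Wolff–Kishner reduction intercepted by a carbonyl electrophile. No ring is closed and no stereocentre is formed; the E/Z ratio is deliberately left uncontrolled because step 8 saturates the alkene. The step needs cross- over homo-coupling and C–C bond formation over azine condensation: the first is secured because only 11 is turned into its hydrazone (one equivalent of hydrazine, before 10 is added) and 10 has a single formyl group with no enolisable C–H, the second by the chelating Ru catalyst, which channels the hydrazone into the C-nucleophilic pathway. Benzyl and methyl aryl ethers should be inert to these mildly basic, redox-neutral conditions.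

Step 8
Reactants: 13 2,3,4',5'-tetrakis(benzyloxy)-5-[2-(3-methoxyphenyl)ethenyl]-2'-[2-(3-methoxyphenyl)ethyl]-1,1'-biphenyl
Product: 14 isoplagilin, 2',5-bis[2-(3-methoxyphenyl)ethyl]-[1,1'-biphenyl]-2,3,4',5'-tetrol
Conditions: H2 (1 atm), 10% Pd/C, EtOAc/MeOH, rt, work-up under argon
Reagents that add atoms: none
Why: Heterogeneous hydrogenation and hydrogenolysis over Pd/C should saturate both stilbene isomers and cleave the four benzyl ethers in one operation, while the aryl methyl ethers and the biaryl are inert.

**Compound list**

1 | 3,4-bis(benzyloxy)benzaldehyde | O=Cc1ccc(OCc2ccccc2)c(OCc2ccccc2)c1 | starting material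
2 | 2-bromo-4,5-bis(benzyloxy)benzaldehyde | O=Cc1cc(OCc2ccccc2)c(OCc2ccccc2)cc1Br | intermediate
3 | (3-methoxybenzyl)triphenylphosphonium chloride | COc1cccc(C[P+](c2ccccc2)(c2ccccc2)c2ccccc2)c1.[Cl-] | starting material
4 | (3-methoxybenzylidene)triphenylphosphorane (ylide, not isolated) | COc1cccc(C=P(c2ccccc2)(c2ccccc2)c2ccccc2)c1 | intermediate
5 | 1,2-bis(benzyloxy)-4-bromo-5-[2-(3-methoxyphenyl)ethenyl]benzene (E/Z mixture, geometry left open) | COc1cccc(C=Cc2cc(OCc3ccccc3)c(OCc3ccccc3)cc2Br)c1 | intermediate
6 | 1,2-bis(benzyloxy)-4-bromo-5-[2-(3-methoxyphenyl)ethyl]benzene | COc1cccc(CCc2cc(OCc3ccccc3)c(OCc3ccccc3)cc2Br)c1 | intermediate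
7 | 3-bromo-4,5-dihydroxybenzaldehyde | O=Cc1cc(O)c(O)c(Br)c1 | starting material
8 | 3,4-bis(benzyloxy)-5-bromobenzaldehyde | O=Cc1cc(OCc2ccccc2)c(OCc2ccccc2)c(Br)c1 | intermediate
9 | 3,4-bis(benzyloxy)-5-(4,4,5,5-tetramethyl-1,3,2-dioxaborolan-2-yl)benzaldehyde | O=Cc1cc(OCc2ccccc2)c(OCc2ccccc2)c(B2OC(C)(C)C(C)(C)O2)c1 | intermediate
10 | 4',5,5',6-tetrakis(benzyloxy)-2'-[2-(3-methoxyphenyl)ethyl]-[1,1'-biphenyl]-3-carbaldehyde | COc1cccc(CCc2cc(OCc3ccccc3)c(OCc3ccccc3)cc2-c2cc(C=O)cc(OCc3ccccc3)c2OCc2ccccc2)c1 | intermediate
11 | 3-methoxybenzaldehyde | COc1cccc(C=O)c1 | starting material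
12 | (E)-3-methoxybenzaldehyde hydrazone (not isolated) | COc1cccc(/C=N/N)c1 | intermediate
13 | 2,3,4',5'-tetrakis(benzyloxy)-5-[2-(3-methoxyphenyl)ethenyl]-2'-[2-(3-methoxyphenyl)ethyl]-1,1'-biphenyl (E/Z mixture, geometry left open) | COc1cccc(C=Cc2cc(OCc3ccccc3)c(OCc3ccccc3)c(-c3cc(OCc4ccccc4)c(OCc4ccccc4)cc3CCc3cccc(OC)c3)c2)c1 | intermediate
14 | isoplagilin, 2',5-bis[2-(3-methoxyphenyl)ethyl]-[1,1'-biphenyl]-2,3,4',5'-tetrol (achiral) | COc1cccc(CCc2cc(O)c(O)c(-c3cc(O)c(O)cc3CCc3cccc(OC)c3)c2)c1 | target

**Summary**

Total step count: 8. Longest linear sequence: 6 steps (steps 1, 2, 3, 6, 7, 8, from compound 1).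

Steps most likely to fail:

1. Step 7. Condensation of the N–H hydrazone with the aldehyde to an azine, or base-induced loss of N2 from the hydrazone before C–C bond formation, may outrun the Ru-mediated coupling; the elimination to the alkene may also stall. The fallback sets out from 10 and returns at 13: Wittig olefination of 10 with the phosphorus ylide 4, generated from 3 with KOtBu in THF at 0 °C, should give 13 directly as an E/Z mixture. This replaces the umpolung coupling by a conventional ylide–carbonyl olefination and needs no new compound.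

2. Step 6. Oxidative addition into the hindered, electron-rich bromide may be slow, so that protodeboronation of the ortho-alkoxy boronate competes. The fallback sets out from 6 and returns at 10: bromine–lithium exchange on 6 (n-BuLi, THF, −78 °C) should give [4,5-bis(benzyloxy)-2-[2-(3-methoxyphenyl)ethyl]phenyl]lithium F1, and transmetalation with ZnCl2 should give [4,5-bis(benzyloxy)-2-[2-(3-methoxyphenyl)ethyl]phenyl]zinc chloride F2. Negishi coupling of F2 with bromide 8 (Pd2(dba)3, SPhos, THF, 50 °C) should then give 10. The nucleophile is thus an organozinc made without boron or aqueous base, and step 5 is no longer needed.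

3. Step 3. Hydrogen transfer from diimide to the ortho-bromostilbene may stay incomplete, leaving alkene that is hard to separate from the product. The fallback sets out from 2 and returns at 6, replacing steps 2 and 3: NaBH4 reduction of 2 (MeOH/THF, 0 °C) should give [4,5-bis(benzyloxy)-2-bromophenyl]methanol F3, and PBr3 (CH2Cl2, 0 °C) should give 1,2-bis(benzyloxy)-4-bromo-5-(bromomethyl)benzene F4. Cu-catalysed coupling of F4 with commercial 3-methoxybenzylmagnesium chloride (Li2CuCl4 cat., THF, −30 °C) should give 6 with the saturated bridge made directly, so that no alkene has to be reduced.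

Further compounds
F0 | step 7 | none | none
F1 | step 6 | [4,5-bis(benzyloxy)-2-[2-(3-methoxyphenyl)ethyl]phenyl]lithium | COc1cccc(CCc2cc(OCc3ccccc3)c(OCc3ccccc3)cc2[Li])c1
F2 | step 6 | [4,5-bis(benzyloxy)-2-[2-(3-methoxyphenyl)ethyl]phenyl]zinc chloride | COc1cccc(CCc2cc(OCc3ccccc3)c(OCc3ccccc3)cc2[Zn]Cl)c1
F3 | step 3 | [4,5-bis(benzyloxy)-2-bromophenyl]methanol | OCc1cc(OCc2ccccc2)c(OCc2ccccc2)cc1Br
F4 | step 3 | 1,2-bis(benzyloxy)-4-bromo-5-(bromomethyl)benzene | BrCc1cc(OCc2ccccc2)c(OCc2ccccc2)cc1Br
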